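The earlier runs and the new flask were computed with made-up constants.

The summer run slows hard: it makes 0.0208 M of target in its first 0.67 h and 7.10 mM in its last 2.50 h. Your first guess is that the charge is running down, so reckon with what is left, not with what is made.

| flask | starting material | reagent | free catalyst | time |
|---|---|---|---|---|
| summer | 0.120 M | 0.240 M | 0.00360 M |  |
| winter | 0.120 M | 0.480 M | 0.00360 M |  |
| midnight | 0.240 M | 0.240 M | 0.00360 M |  |
| autumn | 0.120 M | 0.240 M | 0.00180 M |  |
| noon | 0.300 M | 0.600 M | 0.00360 M | 6.7 h |

- summer run (time / h: [target] / M): 0.27: 0.0090; 0.42: 0.0148; 0.67: 0.0208; 1.1: 0.0313; 1.7: 0.0422; 2.7: 0.0534; 4.2: 0.0646; 6.7: 0.0717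
- winter run (time / h: [target] / M): 0.27: 0.0187; 0.42: 0.0263; 0.67: 0.0384; 1.1: 0.0544; 1.7: 0.0688; 2.7: 0.0841; 4.2: 0.0934; 6.7: 0.0974
- midnight run (time / h: [target] / M): 0.27: 0.0183; 0.42: 0.0272; 0.67: 0.0406; 1.1: 0.0577; 1.7: 0.0770; 2.7: 0.0974; 4.2: 0.1144; 6.7: 0.1261
- autumn run (time / h: [target] / M): 0.27: 0.0057; 0.42: 0.0082; 0.67: 0.0132; 1.1: 0.0204; 1.7: 0.0271; 2.7: 0.0359; 4.2: 0.0446; 6.7: 0.0520

(standard deviation of a reading: 4 × 10⁻⁴ M)

* how the opening rate goes with [free catalyst] round the charge of the summer run: the exponent of the rate at two percent of starting material gone to target
* how the opening rate goes with [reagent] round the charge of the summer run: the exponent of the rate at two percent of starting material gone to target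
* target in the noon run at 6.7 h, as a share of the starting material charged

- Overall: starting material + reagent -> target, with free catalyst as catalyst.
- Constant volume, constant temperature.
- An order is taken over about fifteen percent of the charge, up and down.

Write S for starting material, the limiting reagent in the summer run, and R for reagent; subtract target from each charge to get what is left. The summer run reaches 4.63 M⁻¹ at 6.7 h on the exposure E: the ratio R to S now, over that ratio at the charge, take the natural log, divide by the difference of the charges. With equal charges, as in the midnight run, E is one over S now minus one over S at the charge. If the rate goes as S times R, E comes out the same at the same hour for different charges of S and R with the same catalyst charge.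

Test it. At 1.7 h, E reads 2.00 M⁻¹ in summer, 1.94 M⁻¹ in winter and 1.97 M⁻¹ at midnight, so I take the reagent order as one. But E itself slows in the summer run: it gains 2.00 M⁻¹ in the first 1.7 h and 2.63 M⁻¹ in the next 5.00 h, which is less per hour than at first. I read that as the catalyst's work fading with the hours.

For the catalyst order, the first readings of summer and autumn give 0.659. That rests on a small reading against the scatter, though, and the final exposures, with autumn at 2.70 M⁻¹, give 0.778. I take the middle, 0.719.

The noon run has summer's catalyst charge and is asked at summer's last hour, so put summer's E into it, and the reckoning says 85.7 % of its starting material turns to target. The objection is the winter run: at 6.7 h its E is 4.01 M⁻¹, lower than summer's, and winter has the smaller fraction of starting material left, 18.8 % against 40.2 %, and noon too is reckoned to go that far. Winter's E gives noon 82.3 %, and that is my figure.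

The forecast says 0.73 for the catalyst order, 0.98 for the reagent order and, shaded down for the extrapolation, 82 % for noon, and holds that “The slowdown follows clock time, not conversion”.

The noon run gives 80.6 %, with 0.70 for the catalyst order and 1.0 for the reagent order, and the forecast stood within its margins.

    2 free catalyst ⇌ catalyst dimer, settled at all times (196.0 M⁻¹)
    free catalyst + starting material + reagent → target + free catalyst (662.4 M⁻² h⁻¹)
    free catalyst → spent catalyst (0.3182 h⁻¹)
    target → decomposed product (0.02106 h⁻¹)

In this scheme target goes on to decomposed product with k3 = 0.0211 h⁻¹. Turned back through the fraction left, noon's share is an exposure of 3.75 M⁻¹, lower than winter's 4.01 M⁻¹. Put into the winter charge, that exposure gives 0.0951 M of target, and the winter run read 0.0974 M at 6.7 h.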